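**Plan**

- Target numbering: lactone O1, C2(=O), C3, C4(OH), C5(Me); side chain C6H2, C7(Me)(OH), C8–C23. Enabling feature: C2–C3–C4–C5–C6–C7 is an unbroken six-carbon run from the acyl carbon to the oxygen-bearing quaternary C7. Trading the C7–O bond for a C2–C7 bond therefore closes a cyclohexanone with C7 as α-quaternary carbon and C4/C5 as a ring trans-diol.
- Retrosynthetic cuts, in order: acyl bond O1–C2 (moved to the C7 oxygen, γ-lactone back to ε-lactone); C7–O (Baeyer–Villiger, back to C2–C7); C9=C10 (cross-metathesis); C5–OH (epoxide hydrolysis); C7–C8 (Pd allylation). The carbocycle is the ring of 2,4-dimethylphenol.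
- Forward: Birch reduction delivers the six-membered ring, allyl (C8–C10) is attached at C7, the ring alkene becomes the trans-diol, and metathesis plus hydrogenation complete the chain to C23. Oxygen insertion then gives the seven-membered lactone and acyl transfer contracts it to the five-membered one.
- Stereochemistry: C7 from the (S)-t-Bu-PHOX/Pd allylation. C4 and C5 from a catalyst-set temporary carbinol at C2 that steers a vanadium epoxidation to one ring face, with water then entering at C5 with inversion. The carbinol is oxidised back, and C7 migrates with retention in the key step.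

Key step: step 10

Assumption: the sense of induction known for (S)-t-Bu-PHOX with the 2-methylcyclohexanone enolate is taken to hold for the 2,4-dimethylcyclohexa-1,4-dienolate; the 6R descriptor of 5 differs from the parent only through CIP priorities.
Assumption: the cross-metathesis alkene is drawn E; its geometry is irrelevant because it is hydrogenated in the next step.

**Route**

Step 1
Reactants: 1 2,4-dimethylphenol
Product: 2 tert-butyl(2,4-dimethylphenoxy)dimethylsilane
Conditions: TBSCl, imidazole, DMF, rt
Reagents that add atoms: tert-butyldimethylsilyl chloride, CC(C)(C)[Si](C)(C)Cl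
Why: Imidazole-promoted silylation of an unhindered phenol (silyl ether formation); the TBS ether, unlike a TMS ether, should survive dissolving-metal conditions.

Step 2
Reactants: 2 tert-butyl(2,4-dimethylphenoxy)dimethylsilane
Product: 3 tert-butyl[(2,4-dimethylcyclohexa-1,4-dien-1-yl)oxy]dimethylsilane
Conditions: Li, NH3(l), THF, t-BuOH, −78 → −33 °C
Reagents that add atoms: none
Why: Birch reduction of an aryl silyl ether protonates the two unsubstituted carbons C3 and C6, so the oxygen and both methyl groups stay on the surviving double bonds and the tetrasubstituted silyl enol ether is formed as one regioisomer (no stereocentre).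

Step 3
Reactants: 3 tert-butyl[(2,4-dimethylcyclohexa-1,4-dien-1-yl)oxy]dimethylsilane; 4 diallyl carbonate
Product: 5 (6R)-4,6-dimethyl-6-(prop-2-en-1-yl)cyclohex-3-en-1-one
Conditions: Pd2(dba)3 (2.5 mol%), (S)-t-Bu-PHOX (6.25 mol%), TBAT (35 mol%), THF, 25 °C
Reagents that add atoms: diallyl carbonate (4), C=CCOC(=O)OCC=C
Why: Enantioselective Tsuji allylation of a silyl enol ether: the allyloxide released from the carbonate (fluoride-initiated) desilylates 3 to a regiodefined enolate, which couples inside the (PHOX)Pd π-allyl complex, the (S)-ligand selecting the enolate face and setting the quaternary carbon as R.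

Step 4
Reactants: 5 (6R)-4,6-dimethyl-6-(prop-2-en-1-yl)cyclohex-3-en-1-one
Product: 6 (1R,6R)-4,6-dimethyl-6-(prop-2-en-1-yl)cyclohex-3-en-1-ol
Conditions: (S)-Me-CBS oxazaborolidine (20 mol%), catecholborane, toluene, −78 → −40 °C; MeOH quench
Reagents that add atoms: none
Why: Corey–Bakshi–Shibata reduction: the catalyst tells the quaternary α-carbon (large) from the α′-methylene (small) and delivers hydride to the face that puts the new hydroxyl cis to the methyl of the quaternary centre (1R); catecholborane does not hydroborate the alkenes at this temperature, and the minor enantiomer of 5 ends up in a diastereomeric alcohol that should be removable by chromatography.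

Step 5
Reactants: 6 (1R,6R)-4,6-dimethyl-6-(prop-2-en-1-yl)cyclohex-3-en-1-ol
Product: 7 (1S,3R,4R,6R)-4,6-dimethyl-4-(prop-2-en-1-yl)-7-oxabicyclo[4.1.0]heptan-3-ol
Conditions: VO(acac)2 (5 mol%), t-BuOOH (decane), CH2Cl2, 0 °C → rt
Reagents that add atoms: tert-butyl hydroperoxide, CC(C)(C)OO
Why: Vanadium-catalysed hydroxyl-directed epoxidation of a cyclohex-3-enol: the pseudoaxial vanadate ester delivers oxygen to the trisubstituted ring alkene on the hydroxyl face, setting both epoxide carbons syn to OH, while the monosubstituted, more remote allyl alkene should react far more slowly.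

Step 6
Reactants: 7 (1S,3R,4R,6R)-4,6-dimethyl-4-(prop-2-en-1-yl)-7-oxabicyclo[4.1.0]heptan-3-ol
Product: 8 (1S,4R,6R)-4,6-dimethyl-4-(prop-2-en-1-yl)-7-oxabicyclo[4.1.0]heptan-3-one
Conditions: Dess–Martin periodinane, NaHCO3, CH2Cl2, 0 °C → rt; used crude
Reagents that add atoms: none
Why: Dess–Martin oxidation under buffered, non-basic conditions returns the ketone without touching the epoxide or the stereocentres; the β,γ-epoxy ketone is prone to base-induced β-elimination and is therefore carried on without chromatography.

Step 7
Reactants: 8 (1S,4R,6R)-4,6-dimethyl-4-(prop-2-en-1-yl)-7-oxabicyclo[4.1.0]heptan-3-one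
Product: 9 (2R,4S,5S)-4,5-dihydroxy-2,4-dimethyl-2-(prop-2-en-1-yl)cyclohexan-1-one
Conditions: HClO4 (5 mol%), THF–H2O 3:1, 0 °C
Reagents that add atoms: water, O
Why: Acid-catalysed epoxide hydrolysis: water attacks the protonated epoxide at the tertiary carbon with inversion (Markovnikov, trans-diaxial opening through the half-chair with allyl pseudoaxial), so the tertiary hydroxyl ends up cis to the allyl group and the untouched secondary C–O bond completes the trans-diol; epoxide opening should be far faster than acid-catalysed enolisation, so the β-hydroxy ketone should survive.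

Step 8
Reactants: 9 (2R,4S,5S)-4,5-dihydroxy-2,4-dimethyl-2-(prop-2-en-1-yl)cyclohexan-1-one; 10 1-pentadecene
Product: 11 (2R,4S,5S)-2-[(2E)-hexadec-2-en-1-yl]-4,5-dihydroxy-2,4-dimethylcyclohexan-1-one
Conditions: 10 (4 equiv), Grubbs II catalyst (5 mol%), CH2Cl2, 40 °C
Reagents that add atoms: 1-pentadecene (10), C=CCCCCCCCCCCCCC
Why: Olefin cross-metathesis between the allyl terminus and an excess of the terminal alkene, with loss of ethene; ketone and free hydroxyls are tolerated by the ruthenium carbene and no stereocentre is involved.

Step 9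
Reactants: 11 (2R,4S,5S)-2-[(2E)-hexadec-2-en-1-yl]-4,5-dihydroxy-2,4-dimethylcyclohexan-1-one
Product: 12 (2R,4S,5S)-2-hexadecyl-4,5-dihydroxy-2,4-dimethylcyclohexan-1-one
Conditions: H2 (1 atm), 10% Pd/C, EtOAc, rt
Reagents that add atoms: none
Why: Heterogeneous catalytic hydrogenation of the only C=C bond left in the molecule; ketone, hydroxyls and stereocentres are unaffected.

Step 10
Reactants: 12 (2R,4S,5S)-2-hexadecyl-4,5-dihydroxy-2,4-dimethylcyclohexan-1-one
Product: 13 (4S,5S,7R)-7-hexadecyl-4,5-dihydroxy-5,7-dimethyloxepan-2-one
Conditions: mCPBA, NaHCO3, CH2Cl2, 0 °C → rt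
Reagents that add atoms: 3-chloroperbenzoic acid, O=C(OO)c1cccc(Cl)c1
Why: Baeyer–Villiger oxidation: the peracid adds to the ketone carbonyl and the Criegee adduct rearranges by a concerted 1,2-shift of the quaternary α-carbon (target C7) from carbon to the proximal peroxide oxygen, with loss of 3-chlorobenzoate, which forms the C7–O bond. The closest known reaction type is the peracid oxidation of 2,2-dialkylcyclohexanones to 7,7-disubstituted oxepan-2-ones. The seven-membered ring arises by ring expansion (oxygen insertion into the C1–C2 bond of the six-membered ring), not by a cyclisation. No stereocentre is created: the migrating carbon keeps its configuration (suprafacial shift, retention) and the two carbinol centres are spectators. The selectivity needed is migration of the quaternary carbon over the α′-methylene; it is secured by the better ability of the fully substituted carbon to carry positive charge in the transition state and by the electron-withdrawing β-hydroxyl on the methylene side. The bicarbonate buffer should keep the medium from dehydrating the β-hydroxy ketone or triggering acyl transfer before 13 is isolated.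

Step 11
Reactants: 13 (4S,5S,7R)-7-hexadecyl-4,5-dihydroxy-5,7-dimethyloxepan-2-one
Product: 14 (4S,5S)-4-hydroxy-5-[(2R)-2-hydroxy-2-methyloctadecyl]-5-methyloxolan-2-one
Conditions: CSA (10 mol%), CH2Cl2, rt
Reagents that add atoms: none
Why: Acid-catalysed translactonisation (intramolecular transesterification): the tertiary hydroxyl γ to the carbonyl adds 5-exo-trig to the lactone carbonyl and the tetrahedral intermediate collapses to the unstrained γ-lactone, releasing the C7 hydroxyl; only acyl C–O bonds change, so all three stereocentres are retained.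

**Compound list**

1 | 2,4-dimethylphenol | Cc1ccc(O)c(C)c1 | starting material
2 | tert-butyl(2,4-dimethylphenoxy)dimethylsilane | Cc1ccc(O[Si](C)(C)C(C)(C)C)c(C)c1 | intermediate
3 | tert-butyl[(2,4-dimethylcyclohexa-1,4-dien-1-yl)oxy]dimethylsilane | CC1=CCC(O[Si](C)(C)C(C)(C)C)=C(C)C1 | intermediate
4 | diallyl carbonate | C=CCOC(=O)OCC=C | starting material
5 | (6R)-4,6-dimethyl-6-(prop-2-en-1-yl)cyclohex-3-en-1-one | C=CC[C@]1(C)CC(C)=CCC1=O | intermediate
6 | (1R,6R)-4,6-dimethyl-6-(prop-2-en-1-yl)cyclohex-3-en-1-ol | C=CC[C@]1(C)CC(C)=CC[C@H]1O | intermediate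
7 | (1S,3R,4R,6R)-4,6-dimethyl-4-(prop-2-en-1-yl)-7-oxabicyclo[4.1.0]heptan-3-ol | C=CC[C@]1(C)C[C@@]2(C)O[C@H]2C[C@H]1O | intermediate
8 | (1S,4R,6R)-4,6-dimethyl-4-(prop-2-en-1-yl)-7-oxabicyclo[4.1.0]heptan-3-one | C=CC[C@]1(C)C[C@@]2(C)O[C@H]2CC1=O | intermediate
9 | (2R,4S,5S)-4,5-dihydroxy-2,4-dimethyl-2-(prop-2-en-1-yl)cyclohexan-1-one | C=CC[C@]1(C)C[C@](C)(O)[C@@H](O)CC1=O | intermediate
10 | 1-pentadecene | C=CCCCCCCCCCCCCC | starting material
11 | (2R,4S,5S)-2-[(2E)-hexadec-2-en-1-yl]-4,5-dihydroxy-2,4-dimethylcyclohexan-1-one | CCCCCCCCCCCCC/C=C/C[C@]1(C)C[C@](C)(O)[C@@H](O)CC1=O | intermediate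
12 | (2R,4S,5S)-2-hexadecyl-4,5-dihydroxy-2,4-dimethylcyclohexan-1-one | CCCCCCCCCCCCCCCC[C@]1(C)C[C@](C)(O)[C@@H](O)CC1=O | intermediate
13 | (4S,5S,7R)-7-hexadecyl-4,5-dihydroxy-5,7-dimethyloxepan-2-one | CCCCCCCCCCCCCCCC[C@]1(C)C[C@](C)(O)[C@@H](O)CC(=O)O1 | intermediate
14 | (4S,5S)-4-hydroxy-5-[(2R)-2-hydroxy-2-methyloctadecyl]-5-methyloxolan-2-one | CCCCCCCCCCCCCCCC[C@@](C)(O)C[C@]1(C)OC(=O)C[C@@H]1O | target

**Step count and risks**

Total step count: 11. Longest linear sequence: 11 steps (from 1).

Steps most likely to fail:

Step 3. Cleavage of the bulky silyl enol ether by the catalytic alkoxide/fluoride may be slow. The liberated enolate could then persist and equilibrate by proton transfer (double-bond migration into conjugation, α′-allylation), eroding regio- and enantiocontrol. The fallback sets out from 3. MeLi in THF (0 °C → rt) converts it into lithium 2,4-dimethylcyclohexa-1,4-dien-1-olate F1. This is O-acylated with allyl chloroformate at −78 °C to give allyl 2,4-dimethylcyclohexa-1,4-dien-1-yl carbonate F2. Pd2(dba)3/(S)-t-Bu-PHOX in THF then effects decarboxylative Tsuji allylation from this neutral precursor, without any external activator, and the route is rejoined at 5.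

Step 4. Face discrimination at the hindered carbonyl may be insufficient, or the catecholborane reduction sluggish. The epimeric carbinol would relay the epoxide to the wrong ring face. The fallback sets out from 5 and dispenses with the hydroxyl relay (steps 4–6). mCPBA (1 equiv), NaHCO3, CH2Cl2, 0 °C should epoxidise the trisubstituted ring alkene chemoselectively over the allyl group. Little facial bias is expected, so 8 would be accompanied by its epoxide epimer, (1R,4R,6S)-4,6-dimethyl-4-(prop-2-en-1-yl)-7-oxabicyclo[4.1.0]heptan-3-one F3. Separation on neutralised silica would be needed before the route is rejoined at 8.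

Step 10. Peracid addition to the α-quaternary ketone may be slow. This leaves time for dehydration of the β-hydroxy ketone and oxidation of the resulting enone, or forces conditions the free diol does not tolerate. The fallback sets out from 12. TESCl/imidazole in DMF at 0 °C should silylate the secondary hydroxyl selectively to (2R,4S,5S)-2-hexadecyl-4-hydroxy-2,4-dimethyl-5-[(triethylsilyl)oxy]cyclohexan-1-one F4, which can no longer dehydrate. Baeyer–Villiger oxidation under more forcing conditions (mCPBA, NaHCO3, 1,2-dichloroethane, 50 °C) then gives (4S,5S,7R)-7-hexadecyl-5-hydroxy-5,7-dimethyl-4-[(triethylsilyl)oxy]oxepan-2-one F5. HF·pyridine in THF at 0 °C removes the silyl group and the route is rejoined at 13.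

Further compounds
F1 | step 3 | lithium 2,4-dimethylcyclohexa-1,4-dien-1-olate | [Li+].[O-]C1=C(C)CC(C)=CC1
F2 | step 3 | allyl 2,4-dimethylcyclohexa-1,4-dien-1-yl carbonate | C=CCOC(=O)OC1=C(C)CC(C)=CC1
F3 | step 4 | (1R,4R,6S)-4,6-dimethyl-4-(prop-2-en-1-yl)-7-oxabicyclo[4.1.0]heptan-3-one | C=CC[C@]1(C)C[C@]2(C)O[C@@H]2CC1=O
F4 | step 10 | (2R,4S,5S)-2-hexadecyl-4-hydroxy-2,4-dimethyl-5-[(triethylsilyl)oxy]cyclohexan-1-one | CCCCCCCCCCCCCCCC[C@]1(C)C[C@](C)(O)[C@@H](O[Si](CC)(CC)CC)CC1=O
F5 | step 10 | (4S,5S,7R)-7-hexadecyl-5-hydroxy-5,7-dimethyl-4-[(triethylsilyl)oxy]oxepan-2-one | CCCCCCCCCCCCCCCC[C@]1(C)C[C@](C)(O)[C@@H](O[Si](CC)(CC)CC)CC(=O)O1
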